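## Structural features

The target is a single oxolane ring (O1, C2, C3, C4, C5) with carbon arms on two adjacent ring carbons: C4 carries a methylene (Cb) bonded to a guaiacyl ring (4-hydroxy-3-methoxyphenyl), and C3 carries a secondary carbinol carbon (Ca) bonded to a syringyl ring (4-hydroxy-3,5-dimethoxyphenyl). There are three contiguous stereocentres, C4 (S), C3 (S) and Ca (S); the ring substituents are trans, and in the extended chain aryl–Ca–C3–C2 the hydroxyl group and the C3–C4 bond lie anti. C2 and C5 are both unsubstituted OCH2 groups, so the ether ring can be closed from a primary 1,4-diol, or carried as a γ-lactone, without touching a stereocentre. The fragile part is the para-hydroxybenzylic alcohol on the syringyl side: once that phenol is free the Ca–O bond ionises readily under acid (quinone methide), it can be hydrogenolysed, and both free phenols are sensitive to oxidants. The trans ring pair is the easy part, because a substituent on C3 steers an incoming group at C4 to the opposite face; the real difficulty is the Ca/C3 pair, which lies across a freely rotating bond with no ring to hold it. The key step exploits the fact that Ca and C3 are the two carbons of an (E)-sinapyl C=C and that C4 is one bond from both: a temporary C4–Ca bond makes C3, C4 and Ca the corners of a cyclopropane fused to a γ-lactone (C5 as carbonyl, O1, C2, C3, C4), so that alkene geometry, not acyclic induction, fixes the Ca/C3 relationship.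

## Logic of the disconnections

20 ⇒ 18. The bonds cut are the two sulfonyl S–O bonds on the phenols and the Si–O bond on Ca. The free para-hydroxybenzylic alcohol is the most sensitive feature, so it is uncovered last. The gain is that every earlier step works on an electron-poor, robust arene. The demand is a deprotection that never ionises the Ca–O bond (fluoride, then alkali).

18 ⇒ 17. The O1–C5 bond is cut (O1–C2 is equivalent). Both carbons next to O1 are primary, so ring closure touches no stereocentre. The ring is reduced to an acyclic 1,4-diol. The demand is that only the two primary hydroxyls react, which the silyl group on the Ca oxygen secures.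

17 ⇒ 16. No skeletal bond is cut; C5 is raised to the carboxyl level and joined to the C2 oxygen as a γ-lactone. The lactone makes C4 enolisable and provides a rigid ring next to C3. The demand is a hydride that spares aryl sulfonates and the silyl ether.

16 ⇒ 11 + 14. The C4–Cb bond is cut. C4 is α to the lactone carbonyl and the bulky C3 arm shields one face, so the trans pair follows from substrate control. The guaiacyl unit becomes a simple benzylic bromide and the C4 stereocentre disappears. The demand is clean mono-alkylation anti to the C3 arm.

14 ⇒ 13 ⇒ 12. The C–Br bond and then the sulfonyl S–O bond are cut. This leads to a cheap benzylic alcohol whose phenol is masked first. The demand is chemoselective O-sulfonylation of the phenol.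

11 ⇒ 10. The Si–O bond is cut. The demand is only that silylation of a hindered secondary alcohol goes to completion.

10 ⇒ 9. The Ca–O bond is cut and the temporary C4–Ca bond is restored. This turns the acyclic Ca/C3 pair into two corners of a cyclopropane. The gain is that their relationship becomes a matter of alkene geometry. The demand on the forward step is cleavage of exactly the C4–Ca bond with inversion at Ca.

9 ⇒ 8. Both bonds from C4 (C4–C3 and C4–Ca) are cut, leaving C4 as a carbene carbon. Two rings and three stereocentres vanish, leaving an achiral (E)-allylic diazoacetate. The demand is enantioface selection by the catalyst and suppression of carbene dimerisation.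

8 ⇒ 7 ⇒ 5 + 6. The C=N2 unit is replaced by C–Br, then the ester C–O bond is cut. The diazo group is thus introduced last, under mild base, from an allylic alcohol and a two-carbon acyl bromide. The demand is that neither step isomerises the alkene.

5 ⇒ 4 ⇒ 2 + 3 ⇒ 1. The allylic alcohol is traced to the ester, the Ca=C3 double bond is cut, and the sulfonyl S–O bond is cut. This leads to a cheap aldehyde and a phosphonate. The demand is high E purity, because this geometry is later transcribed onto Ca; the ester is crystallised to secure it.

## Other disconnections considered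

Alternative 1: The cut removes both carbon bonds of Ca (C3–Ca and Ca–aryl), so that Ca comes from a one-carbon dichloromethyl reagent, dichloromethyllithium A2.
- Forward key step: A2 adds at very low temperature to the boron of the oxolan-3-yl boronic ester A1 (ester of (S,S)-1,2-dicyclohexylethane-1,2-diol). ZnCl2-assisted 1,2-migration of C3 (retention at C3) expels one chloride and gives the α-chloro boronic ester A3. In the same flask the aryl Grignard reagent A4 adds to boron, and a second 1,2-shift displaces the remaining chloride with inversion to give the α-aryl boronic ester A5. Oxidation of the C–B bond of A5 with retention and debenzylation would finish.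
- In favour: Ca is set by the twofold-symmetric diol on boron, a controller independent of C3. Both shifts are stereospecific. Two bonds to Ca form in one flask from the cheapest carbon source.
- Against: A1 already holds both ring stereocentres and needs its own enantio- and diastereoselective synthesis, which this cut does not supply. The migrating group is a branched secondary ring carbon next to the benzyl arm, so the first shift should be slow, and A3 can epimerise by chloride exchange while it waits. The step needs about −100 °C and a stoichiometric chiral diol whose match with C3 is unknown. Final hydrogenolysis of benzyl ethers puts the benzylic Ca–O bond at risk.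
- Comparison: On control of Ca the alternative is the equal of the chosen plan, and arguably the better, because a 1,2-metallate shift has no cationic escape route whereas the cyclopropane opening lies near the SN2/SN1 border. On structure the chosen plan is ahead: one catalytic event sets C3 together with Ca and leaves C4 to substrate control. On step economy the key flask is the equal of the chosen key step (two skeletal bonds each), but the total should be longer once A1 is counted.

Alternative 2: The cut removes C2–C3 and C4–C5, that is the whole C2–O1–C5 unit, leaving the (E)-enoyl imide A6 with an (S)-4-benzyl-oxazolidinone auxiliary.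
- Forward key step: CsF desilylates chloromethyl (trimethylsilyl)methyl ether A7; loss of chloride releases the parent carbonyl ylide A8. A8 adds suprafacially across the C=C of A6 in a 1,3-dipolar cycloaddition to give the oxolane imide A9.
- In favour: the ring and both ring stereocentres arise in one step. The trans relation follows stereospecifically from the E geometry. The auxiliary is recoverable.
- Against: A6 is a 4-aryl-but-2-enoyl system whose double bond can slip into conjugation with the arene under basic fluoride. A8 is short-lived and reacts without a chelating Lewis acid (fluoride would consume one), so the imide conformation is not locked and facial selectivity should be modest. Above all, Ca is not made: A9 must be converted through an N-methoxy-N-methylamide into the aryl ketone A10, and reduction of A10 must then create Ca by 1,2-induction from C3, which is the weakly controlled acyclic pair.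
- Comparison: On ring construction and step economy up to the oxolane the alternative is the better (one step against alkylation, reduction and cyclodehydration). On the trans C3/C4 relation the two are equal, and epimerisation at C3 of A10 would even correct itself towards trans. On mechanism and on the decisive Ca/C3 relation the chosen plan is stronger, since it replaces a ketone reduction of uncertain sense by two stereospecific events.

Alternative 3: The cut removes C3–C4 and Cb–aryl, giving the secondary bromide A11 (a silylated bromohydrin allyl ether with Ca already set) and the aryl iodide A12.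
- Forward key step: a low-valent nickel catalyst (NiBr2 with a bipyridine ligand, reduced by zinc metal) abstracts bromine from A11. The carbon radical at C3 cyclises 5-exo-trig onto the allyl ether, and the new primary radical at Cb is captured by the aryl–nickel species from A12. Reductive elimination gives the fully protected target A13.
- In favour: one step forms the ring, the C3–C4 bond and the aryl–Cb bond. The configuration at the bromide carbon is erased in the planar radical, so it need not be controlled. The guaiacyl unit enters as a stable aryl iodide and no strong base is needed. A13 is one deprotection sequence from the target.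
- Against: both new stereocentres arise under kinetic control of an open-shell step. For a hexenyl radical substituted at the radical carbon, the chair-like transition state usually leans towards the cis ring product, whereas trans is needed. The C3/Ca relation would rest on 1,2-induction in a mobile radical. Premature capture of the secondary radical by nickel would give direct arylation or β-elimination of the silyloxy group. Ca must still be set enantioselectively beforehand.
- Comparison: On step economy and convergence the alternative is the better, and on functional-group tolerance it is the equal or better (neutral reductive conditions). On structure and mechanism the chosen plan is stronger: Ca/C3 comes from a concerted addition and an invertive substitution and C4 from an enolate alkylation, whereas the alternative relies on two radical selectivities, one of which is expected to oppose the target. Both plans need exactly one enantioselective operation.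

Key step: step 6

Remarks on the chemistry (assumptions):
- Lactone 9 has to be the (1R,5S,6S) isomer with the aryl group exo; inversion at Ca then gives the (S)-carbinol next to (S)-C3, so the structures of 8 and 9 are consistent with the target and are used unchanged.
- The 4S antipode of the carboxamidate catalyst is taken to give this sense, as in the (1R,5S) series of simpler allylic diazoacetates; the 4R catalyst is the remedy if the sense proves opposite.
- Design points: the arenesulfonate on the syringyl oxygen is kept, and the same group is put on the guaiacyl oxygen so that both are removed together; E purity is secured at crystalline ester 4; LiBH4 is used for the lactone reduction to spare the sulfonates; the side chain starts from vanillyl alcohol to save a step.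

## Steps

Step 1
Reactants: 1 syringaldehyde
Product: 2 O-tosylsyringaldehyde (4-formyl-2,6-dimethoxyphenyl 4-methylbenzenesulfonate)
Conditions: TsCl, Et3N, DMAP (cat.), CH2Cl2, 0 °C to rt
Reagents that add atoms: p-toluenesulfonyl chloride, Cc1ccc(cc1)S(=O)(=O)Cl
Why: O-sulfonylation of a phenol; the sulfonate masks the phenol against base, hydride and the carbene, and makes the arene a weak donor for the later opening.

Step 2
Reactants: 2 O-tosylsyringaldehyde; 3 triethyl phosphonoacetate
Product: 4 ethyl (E)-3-[3,5-dimethoxy-4-(tosyloxy)phenyl]prop-2-enoate
Conditions: LiCl, DBU, MeCN, rt; recrystallisation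
Reagents that add atoms: none
Why: Horner–Wadsworth–Emmons olefination under mild LiCl/amidine conditions; the stabilised phosphonate anion and an aryl aldehyde should give the E alkene almost exclusively, and crystallisation removes any Z isomer.

Step 3
Reactants: 4 ethyl (E)-3-[3,5-dimethoxy-4-(tosyloxy)phenyl]prop-2-enoate
Product: 5 (E)-O-tosylsinapyl alcohol, (E)-3-[3,5-dimethoxy-4-(tosyloxy)phenyl]prop-2-en-1-ol
Conditions: i-Bu2AlH (2.5 equiv), CH2Cl2, −78 to 0 °C; aq. KNa tartrate
Reagents that add atoms: none
Why: 1,2-reduction of a conjugated ester to the allylic alcohol by an aluminium hydride; the C=C geometry and the aryl sulfonate are not touched at low temperature.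

Step 4
Reactants: 5 (E)-O-tosylsinapyl alcohol; 6 bromoacetyl bromide
Product: 7 (E)-O-tosylsinapyl bromoacetate
Conditions: NaHCO3, MeCN, 0 °C
Reagents that add atoms: none
Why: O-acylation of a primary allylic alcohol by an acyl bromide; the weak insoluble base scavenges HBr without allylic substitution or alkene isomerisation.

Step 5
Reactants: 7 (E)-O-tosylsinapyl bromoacetate
Product: 8 (E)-O-tosylsinapyl diazoacetate
Conditions: TsNHNHTs (2 equiv), DBU (5 equiv), THF, 0 °C
Reagents that add atoms: N,N'-ditosylhydrazine, Cc1ccc(cc1)S(=O)(=O)NNS(=O)(=O)c1ccc(C)cc1
Why: Diazoacetate synthesis from a bromoacetate: the hydrazide nitrogen displaces bromide and two base-induced losses of sulfinate leave the C=N2 group; the conditions are mild enough for an allylic ester.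

Step 6
Reactants: 8 (E)-O-tosylsinapyl diazoacetate
Product: 9 (1R,5S,6S)-6-[3,5-dimethoxy-4-(tosyloxy)phenyl]-3-oxabicyclo[3.1.0]hexan-2-one (aryl exo)
Conditions: Rh2(4S-MPPIM)4 (1 mol%), CH2Cl2, reflux, slow addition of 8 over several hours
Reagents that add atoms: none
Why: Enantioselective intramolecular cyclopropanation of an allylic diazoacetate with a chiral dirhodium carboxamidate, a known reaction type; MPPIM is methyl (4S)-2-oxo-1-(3-phenylpropanoyl)imidazolidine-4-carboxylate and the metal is divalent rhodium. The diazo carbon binds to an axial site of the Rh–Rh core, N2 leaves, and the electrophilic rhodium carbene adds to the tethered C=C in one concerted, asynchronous [2+1] event that forms C4–C3 and the temporary C4–Ca bond. The γ-lactone closes because the three-atom ester tether forces the carbene carbon onto the near alkene carbon (a 5-exo mode with respect to the C=C), and the three-membered ring closes in the same event on the benzylic carbon (3-exo), so the ring fusion can only be cis. Ca is controlled by the alkene: syn addition keeps the E geometry, which places the aryl group exo and trans to C2. C3 and C4 are controlled by the catalyst, whose ligand ester groups around the carbene leave only one alkene face open; the 4S ligand set is the one expected to give the (1R,5S) fusion. The step needs enantioface selection and preference for cyclopropanation over carbene dimerisation; the first is secured by the acylimidazolidinone ligands, which suit trans-disubstituted allyl esters, the second by slow addition of 8. The arenesulfonate is inert to the carbene, and the arene is held too far from the carbene carbon for addition to the ring.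

Step 7
Reactants: 9 (1R,5S,6S)-6-[3,5-dimethoxy-4-(tosyloxy)phenyl]-3-oxabicyclo[3.1.0]hexan-2-one
Product: 10 (4S)-4-[(S)-hydroxy[3,5-dimethoxy-4-(tosyloxy)phenyl]methyl]oxolan-2-one
Conditions: TfOH (cat.), H2O (5 equiv), (CF3)2CHOH, 40 °C
Reagents that add atoms: water, O
Why: Acid-promoted homoconjugate (SN2-type) opening of an aryl- and acyl-substituted cyclopropane by an oxygen nucleophile, a known solvolytic reaction of donor–acceptor cyclopropanes. Protonation of the lactone carbonyl weakens C4–Ca, the only ring bond that is both benzylic and α to the carbonyl; water attacks Ca from the side opposite C4, so Ca is inverted to (S), C3 is untouched, and the enol at C4 tautomerises to the lactone CH2. The sulfonate and the two meta methoxy groups keep the arene a weak donor, which disfavours a free benzylic cation in the ionising solvent.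

Step 8
Reactants: 10 (4S)-4-[(S)-hydroxy[3,5-dimethoxy-4-(tosyloxy)phenyl]methyl]oxolan-2-one
Product: 11 (4S)-4-[(S)-(tert-butyldimethylsilyloxy)[3,5-dimethoxy-4-(tosyloxy)phenyl]methyl]oxolan-2-one
Conditions: TBSOTf, 2,6-lutidine, CH2Cl2, −78 to 0 °C
Reagents that add atoms: tert-butyldimethylsilyl triflate, CC(C)(C)[Si](C)(C)OS(=O)(=O)C(F)(F)F
Why: Silylation of a hindered secondary alcohol with a silyl triflate; it blocks translactonisation, adds bulk for the facial control in step 11, and keeps the Ca oxygen out of the ring closure in step 13.

Step 9
Reactants: 12 vanillyl alcohol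
Product: 13 4-(hydroxymethyl)-2-methoxyphenyl 4-methylbenzenesulfonate
Conditions: TsCl (1.05 equiv), K2CO3, acetone, rt
Reagents that add atoms: p-toluenesulfonyl chloride, Cc1ccc(cc1)S(=O)(=O)Cl
Why: Chemoselective O-sulfonylation: carbonate deprotonates only the phenol, and the phenoxide is far more nucleophilic than the benzylic alcohol.

Step 10
Reactants: 13 4-(hydroxymethyl)-2-methoxyphenyl 4-methylbenzenesulfonate
Product: 14 4-(bromomethyl)-2-methoxyphenyl 4-methylbenzenesulfonate
Conditions: PBr3 (0.4 equiv), CH2Cl2, 0 °C
Reagents that add atoms: phosphorus tribromide, BrP(Br)Br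
Why: Conversion of a benzylic alcohol into the bromide through a phosphite ester; the electron-poor arene makes the bromide a stable SN2 electrophile that cannot form a quinone methide.

Step 11
Reactants: 11 (4S)-4-[(S)-(tert-butyldimethylsilyloxy)[3,5-dimethoxy-4-(tosyloxy)phenyl]methyl]oxolan-2-one; 14 4-(bromomethyl)-2-methoxyphenyl 4-methylbenzenesulfonate
Product: 16 (3S,4S)-4-[(S)-(tert-butyldimethylsilyloxy)[3,5-dimethoxy-4-(tosyloxy)phenyl]methyl]-3-[3-methoxy-4-(tosyloxy)benzyl]oxolan-2-one, via lithium enolate 15 (not isolated)
Conditions: LiN(SiMe3)2 (1.05 equiv), THF, −78 °C; then 14, DMPU, −78 to −40 °C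
Reagents that add atoms: none
Why: Alkylation of a γ-butyrolactone lithium enolate with a benzylic bromide; the bromide approaches the planar enolate anti to the bulky silyloxy(aryl)methyl arm on the neighbouring carbon, which sets C4 (S) trans to C3. The non-nucleophilic amide base and low temperature spare the sulfonates and limit dialkylation.

Step 12
Reactants: 16 (3S,4S)-4-[(S)-(tert-butyldimethylsilyloxy)[3,5-dimethoxy-4-(tosyloxy)phenyl]methyl]-3-[3-methoxy-4-(tosyloxy)benzyl]oxolan-2-one
Product: 17 (2S,3S)-2-[(S)-(tert-butyldimethylsilyloxy)[3,5-dimethoxy-4-(tosyloxy)phenyl]methyl]-3-[3-methoxy-4-(tosyloxy)benzyl]butane-1,4-diol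
Conditions: LiBH4, THF, MeOH (1 equiv), 0 °C to rt
Reagents that add atoms: none
Why: Borohydride reduction of a lactone to the 1,4-diol; LiBH4 leaves aryl sulfonates and silyl ethers alone and is too weakly basic to epimerise C4.

Step 13
Reactants: 17 (2S,3S)-2-[(S)-(tert-butyldimethylsilyloxy)[3,5-dimethoxy-4-(tosyloxy)phenyl]methyl]-3-[3-methoxy-4-(tosyloxy)benzyl]butane-1,4-diol
Product: 18 tert-butyldimethylsilyl ether bis-tosylate of the target, (3S,4S)-3-[(S)-(tert-butyldimethylsilyloxy)[3,5-dimethoxy-4-(tosyloxy)phenyl]methyl]-4-[3-methoxy-4-(tosyloxy)benzyl]oxolane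
Conditions: PPh3, DIAD, THF, 0 °C to rt
Reagents that add atoms: none
Why: Mitsunobu cyclodehydration of a 1,4-diol: one primary hydroxyl is activated as the oxyphosphonium ion and displaced by the other (5-exo-tet). Both carbons are CH2, so no stereocentre is involved, and the silylated Ca oxygen cannot compete.

Step 14
Reactants: 18 tert-butyldimethylsilyl ether bis-tosylate of the target
Product: 20 (S)-(4-hydroxy-3,5-dimethoxyphenyl)[(3S,4S)-4-(4-hydroxy-3-methoxybenzyl)oxolan-3-yl]methanol (target), via desilylated bis-tosylate 19 (not isolated)
Conditions: Bu4NF, THF, rt; then 2 M aq. KOH, t-BuOH, 60 °C; aq. NH4Cl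
Reagents that add atoms: none
Why: Fluoride-mediated desilylation followed by alkaline hydrolysis of the aryl sulfonates; hydroxide attacks sulfur, so the S–O bonds break and the aryl C–O bonds and Ca stay as they are. The medium is never acidic while the phenols are free, so the Ca–O bond is not ionised, and the absence of an alcohol solvent avoids O-alkylation of the phenoxides.

## Compound list

1 | syringaldehyde | COc1cc(C=O)cc(OC)c1O | starting material
2 | O-tosylsyringaldehyde | COc1cc(C=O)cc(OC)c1OS(=O)(=O)c1ccc(C)cc1 | intermediate
3 | triethyl phosphonoacetate | CCOC(=O)CP(=O)(OCC)OCC | starting material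
4 | ethyl (E)-3-[3,5-dimethoxy-4-(tosyloxy)phenyl]prop-2-enoate | CCOC(=O)/C=C/c1cc(OC)c(OS(=O)(=O)c2ccc(C)cc2)c(OC)c1 | intermediate
5 | (E)-O-tosylsinapyl alcohol | OC/C=C/c1cc(OC)c(OS(=O)(=O)c2ccc(C)cc2)c(OC)c1 | intermediate
6 | bromoacetyl bromide | BrCC(Br)=O | starting material
7 | (E)-O-tosylsinapyl bromoacetate | BrCC(=O)OC/C=C/c1cc(OC)c(OS(=O)(=O)c2ccc(C)cc2)c(OC)c1 | intermediate
8 | (E)-O-tosylsinapyl diazoacetate | COc1cc(/C=C/COC(=O)C=[N+]=[N-])cc(OC)c1OS(=O)(=O)c1ccc(C)cc1 | intermediate
9 | (1R,5S,6S)-6-[3,5-dimethoxy-4-(tosyloxy)phenyl]-3-oxabicyclo[3.1.0]hexan-2-one (aryl exo) | O=C1OC[C@H]2[C@H](c3cc(OC)c(OS(=O)(=O)c4ccc(C)cc4)c(OC)c3)[C@@H]12 | intermediate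
10 | (4S)-4-[(S)-hydroxy[3,5-dimethoxy-4-(tosyloxy)phenyl]methyl]oxolan-2-one | O=C1OC[C@@H]([C@H](O)c2cc(OC)c(OS(=O)(=O)c3ccc(C)cc3)c(OC)c2)C1 | intermediate
11 | (4S)-4-[(S)-(tert-butyldimethylsilyloxy)[3,5-dimethoxy-4-(tosyloxy)phenyl]methyl]oxolan-2-one | O=C1OC[C@@H]([C@H](O[Si](C)(C)C(C)(C)C)c2cc(OC)c(OS(=O)(=O)c3ccc(C)cc3)c(OC)c2)C1 | intermediate
12 | vanillyl alcohol (4-hydroxy-3-methoxybenzyl alcohol) | COc1cc(CO)ccc1O | starting material
13 | 4-(hydroxymethyl)-2-methoxyphenyl 4-methylbenzenesulfonate | COc1cc(CO)ccc1OS(=O)(=O)c1ccc(C)cc1 | intermediate
14 | 4-(bromomethyl)-2-methoxyphenyl 4-methylbenzenesulfonate | COc1cc(CBr)ccc1OS(=O)(=O)c1ccc(C)cc1 | intermediate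
15 | lithium enolate of 11 (formed in the flask, not isolated) | [Li]OC1=C[C@H]([C@H](O[Si](C)(C)C(C)(C)C)c2cc(OC)c(OS(=O)(=O)c3ccc(C)cc3)c(OC)c2)CO1 | intermediate
16 | (3S,4S)-4-[(S)-(tert-butyldimethylsilyloxy)[3,5-dimethoxy-4-(tosyloxy)phenyl]methyl]-3-[3-methoxy-4-(tosyloxy)benzyl]oxolan-2-one | O=C1OC[C@@H]([C@H](O[Si](C)(C)C(C)(C)C)c2cc(OC)c(OS(=O)(=O)c3ccc(C)cc3)c(OC)c2)[C@@H]1Cc1ccc(OS(=O)(=O)c2ccc(C)cc2)c(OC)c1 | intermediate
17 | (2S,3S)-2-[(S)-(tert-butyldimethylsilyloxy)[3,5-dimethoxy-4-(tosyloxy)phenyl]methyl]-3-[3-methoxy-4-(tosyloxy)benzyl]butane-1,4-diol | OC[C@@H](Cc1ccc(OS(=O)(=O)c2ccc(C)cc2)c(OC)c1)[C@@H](CO)[C@H](O[Si](C)(C)C(C)(C)C)c1cc(OC)c(OS(=O)(=O)c2ccc(C)cc2)c(OC)c1 | intermediate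
18 | (3S,4S)-3-[(S)-(tert-butyldimethylsilyloxy)[3,5-dimethoxy-4-(tosyloxy)phenyl]methyl]-4-[3-methoxy-4-(tosyloxy)benzyl]oxolane | COc1cc(C[C@@H]2COC[C@H]2[C@H](O[Si](C)(C)C(C)(C)C)c2cc(OC)c(OS(=O)(=O)c3ccc(C)cc3)c(OC)c2)ccc1OS(=O)(=O)c1ccc(C)cc1 | intermediate
19 | (S)-[3,5-dimethoxy-4-(tosyloxy)phenyl][(3S,4S)-4-[3-methoxy-4-(tosyloxy)benzyl]oxolan-3-yl]methanol (formed in the flask, not isolated) | COc1cc(C[C@@H]2COC[C@H]2[C@H](O)c2cc(OC)c(OS(=O)(=O)c3ccc(C)cc3)c(OC)c2)ccc1OS(=O)(=O)c1ccc(C)cc1 | intermediate
20 | (S)-(4-hydroxy-3,5-dimethoxyphenyl)[(3S,4S)-4-(4-hydroxy-3-methoxybenzyl)oxolan-3-yl]methanol | COc1cc(C[C@@H]2COC[C@H]2[C@H](O)c2cc(OC)c(O)c(OC)c2)ccc1O | target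

## Step count and least certain steps

Total step count: 14. Longest linear sequence: 12 steps (steps 1 to 8 and 11 to 14, from 1); the side chain (steps 9 and 10) joins at step 11.

Step 6 (key step). What may go wrong: incomplete enantioface discrimination, because the doubly ortho-flanked sulfonyloxy arene differs from the simple cinnamyl esters for which this catalyst type is established, and carbene dimerisation if 8 accumulates. Fallback (resolution in place of asymmetric catalysis): setting out from 8, decomposition with Rh2(OAc)4 (divalent rhodium) should give the racemic lactone, that is 9 together with the enantiomeric lactone F1. Heating the racemate with (S)-1-phenylethylamine opens the lactone ring to the hydroxy amide F2 (from 9) and the diastereomeric hydroxy amide F3 (from F1). These are separated by crystallisation or chromatography. F2 is relactonised with TsOH in warm toluene with loss of the amine, which returns to the route at 9.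

Step 7. What may go wrong: slow opening, because the sulfonylated arene is a weak donor; forcing it may shift the mechanism towards ionisation at Ca, with loss of the stereospecific inversion or elimination to an alkene. Fallback (reagent control in place of the relay): setting out from 9, solvolysis under forcing aqueous acid without regard to stereochemistry gives 10 mixed with the Ca-epimeric hydroxy lactone F4. Dess–Martin oxidation of the mixture converges on the keto lactone F5; non-basic conditions keep C3 intact. Corey–Bakshi–Shibata reduction of F5 with BH3·SMe2 and the (R)-configured methyl oxazaborolidine is expected to give the (S)-carbinol if the aryl group acts as the larger substituent (otherwise the antipode is used), returning at 10.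

Step 11. What may go wrong: slow alkylation next to the very bulky C3 arm, which allows proton transfer and dialkylation, and attack of the amide base on a sulfonate. Fallback (condensation, hydrogenation and equilibration in place of alkylation): setting out from 11 and 13, MnO2 oxidation of 13 gives the aldehyde F6. Aldol addition of enolate 15 to F6 gives the aldol adduct F7 (mixture at the two new centres). Mesylation and DBU elimination lead to the (E)-benzylidene lactone F8. Hydrogenation over palladium on carbon should deliver hydrogen anti to the C3 arm and give the cis lactone F9. DBU then epimerises C4 to the more stable trans isomer, returning at 16.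

Step 13. What may go wrong: migration of the silyl group from the Ca oxygen to the neighbouring primary oxygen (a 1,3-diol relationship) during reduction or activation, after which the freed benzylic hydroxyl would take part in ring closure and give a 2-aryl oxolane. Fallback (no diol at all): setting out from 16, partial reduction with i-Bu2AlH at −78 °C gives the lactol F10. Ionic reduction with Et3SiH and BF3·OEt2 at −78 °C removes the anomeric hydroxyl through the oxocarbenium ion and returns at 18, replacing steps 12 and 13; the electron-poor arene should keep the benzylic silyl ether intact.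

Step 14. What may go wrong: in the hot alkaline stage the syringyl phenoxide may expel the benzylic oxygen (quinone methide), which would epimerise Ca or add solvent, and the doubly flanked sulfonate may cleave slowly. Fallback (reductive cleavage and reversed order): setting out from 18, magnesium in methanol at rt cleaves both S–O bonds by electron transfer while Ca is still silylated, giving the diphenol silyl ether F11. Bu4NF buffered with acetic acid then removes the silyl group and arrives at 20.

## Further compounds

F1 | step 6 | (1S,5R,6R)-6-[3,5-dimethoxy-4-(tosyloxy)phenyl]-3-oxabicyclo[3.1.0]hexan-2-one (enantiomer of 9) | O=C1OC[C@@H]2[C@@H](c3cc(OC)c(OS(=O)(=O)c4ccc(C)cc4)c(OC)c3)[C@H]12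
F2 | step 6 | cis-2-(hydroxymethyl)-trans-3-aryl-N-[(S)-1-phenylethyl]cyclopropane-1-carboxamide with the ring configuration of 9 | O=C(N[C@@H](C)c1ccccc1)[C@H]1[C@@H](CO)[C@@H]1c1cc(OC)c(OS(=O)(=O)c2ccc(C)cc2)c(OC)c1
F3 | step 6 | diastereomeric hydroxy amide with the ring configuration of F1 | O=C(N[C@@H](C)c1ccccc1)[C@@H]1[C@H](CO)[C@H]1c1cc(OC)c(OS(=O)(=O)c2ccc(C)cc2)c(OC)c1
F4 | step 7 | (4S)-4-[(R)-hydroxy[3,5-dimethoxy-4-(tosyloxy)phenyl]methyl]oxolan-2-one (Ca epimer of 10) | O=C1OC[C@@H]([C@@H](O)c2cc(OC)c(OS(=O)(=O)c3ccc(C)cc3)c(OC)c2)C1
F5 | step 7 | (S)-4-[3,5-dimethoxy-4-(tosyloxy)benzoyl]oxolan-2-one | O=C1OC[C@@H](C(=O)c2cc(OC)c(OS(=O)(=O)c3ccc(C)cc3)c(OC)c2)C1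
F6 | step 11 | 4-formyl-2-methoxyphenyl 4-methylbenzenesulfonate | COc1cc(C=O)ccc1OS(=O)(=O)c1ccc(C)cc1
F7 | step 11 | aldol adduct of 11 and F6 (mixture at the two new centres) | O=C1OC[C@@H]([C@H](O[Si](C)(C)C(C)(C)C)c2cc(OC)c(OS(=O)(=O)c3ccc(C)cc3)c(OC)c2)C1C(O)c1ccc(OS(=O)(=O)c2ccc(C)cc2)c(OC)c1
F8 | step 11 | (E)-3-[3-methoxy-4-(tosyloxy)benzylidene] lactone | O=C1OC[C@@H]([C@H](O[Si](C)(C)C(C)(C)C)c2cc(OC)c(OS(=O)(=O)c3ccc(C)cc3)c(OC)c2)/C1=C\c1ccc(OS(=O)(=O)c2ccc(C)cc2)c(OC)c1
F9 | step 11 | cis lactone (C4 epimer of 16) | O=C1OC[C@@H]([C@H](O[Si](C)(C)C(C)(C)C)c2cc(OC)c(OS(=O)(=O)c3ccc(C)cc3)c(OC)c2)[C@H]1Cc1ccc(OS(=O)(=O)c2ccc(C)cc2)c(OC)c1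
F10 | step 13 | lactol from 16 (anomeric mixture) | OC1OC[C@@H]([C@H](O[Si](C)(C)C(C)(C)C)c2cc(OC)c(OS(=O)(=O)c3ccc(C)cc3)c(OC)c2)[C@@H]1Cc1ccc(OS(=O)(=O)c2ccc(C)cc2)c(OC)c1
F11 | step 14 | tert-butyldimethylsilyl ether of the target at the Ca oxygen, both phenols free | COc1cc(C[C@@H]2COC[C@H]2[C@H](O[Si](C)(C)C(C)(C)C)c2cc(OC)c(O)c(OC)c2)ccc1O
A1 | alternative 1 | (S,S)-1,2-dicyclohexylethane-1,2-diol ester of (3S,4S)-4-(4-benzyloxy-3-methoxybenzyl)oxolan-3-ylboronic acid | COc1cc(C[C@@H]2COC[C@H]2B2O[C@@H](C3CCCCC3)[C@H](C3CCCCC3)O2)ccc1OCc1ccccc1
A2 | alternative 1 | dichloromethyllithium | [Li]C(Cl)Cl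
A3 | alternative 1 | α-chloro boronic ester formed after the first 1,2-shift | COc1cc(C[C@@H]2COC[C@H]2[C@H](Cl)B2O[C@@H](C3CCCCC3)[C@H](C3CCCCC3)O2)ccc1OCc1ccccc1
A4 | alternative 1 | 4-benzyloxy-3,5-dimethoxyphenylmagnesium bromide | COc1cc([Mg]Br)cc(OC)c1OCc1ccccc1
A5 | alternative 1 | α-aryl boronic ester with the full carbon skeleton | COc1cc(C[C@@H]2COC[C@H]2[C@H](B3O[C@@H](C4CCCCC4)[C@H](C4CCCCC4)O3)c2cc(OC)c(OCc3ccccc3)c(OC)c2)ccc1OCc1ccccc1
A6 | alternative 2 | (S)-4-benzyl-3-[(E)-4-(4-benzyloxy-3-methoxyphenyl)but-2-enoyl]oxazolidin-2-one | COc1cc(C/C=C/C(=O)N2[C@@H](Cc3ccccc3)COC2=O)ccc1OCc1ccccc1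
A7 | alternative 2 | chloromethyl (trimethylsilyl)methyl ether | C[Si](C)(C)COCCl
A8 | alternative 2 | parent carbonyl ylide | [CH2-][O+]=C
A9 | alternative 2 | trans-4-benzyl-oxolane-3-carbonyl imide | COc1cc(C[C@@H]2COC[C@H]2C(=O)N2[C@@H](Cc3ccccc3)COC2=O)ccc1OCc1ccccc1
A10 | alternative 2 | (4-benzyloxy-3,5-dimethoxyphenyl) [(3S,4S)-4-(4-benzyloxy-3-methoxybenzyl)oxolan-3-yl] ketone | COc1cc(C[C@@H]2COC[C@H]2C(=O)c2cc(OC)c(OCc3ccccc3)c(OC)c2)ccc1OCc1ccccc1
A11 | alternative 3 | allyl ether of the silylated bromohydrin, (R) at Ca, either configuration at the bromide carbon | C=CCOCC(Br)[C@H](O[Si](C)(C)C(C)(C)C)c1cc(OC)c(OCc2ccccc2)c(OC)c1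
A12 | alternative 3 | 1-benzyloxy-4-iodo-2-methoxybenzene | COc1cc(I)ccc1OCc1ccccc1
A13 | alternative 3 | fully protected target (silyl ether, two benzyl ethers) | COc1cc(C[C@@H]2COC[C@H]2[C@H](O[Si](C)(C)C(C)(C)C)c2cc(OC)c(OCc3ccccc3)c(OC)c2)ccc1OCc1ccccc1
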